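**Strategy.** The C9 ketone, the oxygenated C8, the C7–C8 bond and the C11=C13 exo-methylene together are the retron of an oxy-Claisen rearrangement. The ten-membered carbocycle (C1–C10) is therefore formed last. It arises by contraction of a twelve-membered oxacycle in which C9 is linked through an ether oxygen and C13 to C11 of a C6-configured butenolide, while C8 sits outside the ring as a formyl group. Enol silylation and heating bring C8 into the ring and expel O, C13 and C11 from it. The same operation creates the C7–C8 bond, both adjacent stereocentres, the C9 enone carbonyl and the α-methylene-γ-lactone. Both Z-olefins stem from nerol and a Z-selective iodo-olefination.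

Key step: step 12

Remark 1: atom labels C1–C15 are the germacrane numbers of the target (C6 = lactone O–CH, C7 = ring-fusion CH, C8 = acyloxy CH, C9 = ketone, C11=C13 = exo-methylene, C12 = lactone C=O).
Remark 2 (assumption): C9 is carried as a mixture of epimers in 7–16. It becomes sp2 in 17, so its configuration is irrelevant.

Step 1
Reactants: 1 nerol
Product: 2 neryl triethylsilyl ether
Conditions: TESCl, imidazole, CH2Cl2, 0 °C
Reagents that add atoms: chlorotriethylsilane, CC[Si](Cl)(CC)CC
Why: Routine imidazole-promoted silyl-ether protection of the primary allylic alcohol, with TES chosen because the Swern reagent of step 6 oxidises a primary TES ether directly.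

Step 2
Reactants: 2 neryl triethylsilyl ether
Product: 3 (4Z)-4-methyl-6-(triethylsilyloxy)hex-4-enal
Conditions: O3 (1.0 equiv, dye end-point), CH2Cl2, −78 °C; Me2S, −78 °C to rt
Reagents that add atoms: ozone, [O-][O+]=O
Why: Chemoselective ozonolysis with reductive work-up, in which one equivalent of ozone should cleave the remote, electron-richer Me2C=CH olefin in preference to the 2,3-olefin, which is deactivated inductively by the allylic silyloxy group and keeps its Z geometry (later C4=C5).

Step 3
Reactants: 3 (4Z)-4-methyl-6-(triethylsilyloxy)hex-4-enal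
Product: 4 (2Z,6Z)-7-iodo-3-methylocta-2,6-dienyl triethylsilyl ether
Conditions: EtPPh3I, n-BuLi, THF, rt; I2, −78 °C; NaHMDS, −20 °C; then 3, −78 °C
Reagents that add atoms: ethyltriphenylphosphonium iodide, CC[P+](c1ccccc1)(c1ccccc1)c1ccccc1.[I-]; iodine, II
Why: Stork–Zhao-type Wittig iodo-olefination, in which the non-stabilised α-iodoethylidene ylide reacts under kinetic control to give the (Z)-2-iodoalk-2-ene with iodine cis to the chain, fixing the later C1=C10 geometry.

Step 4
Reactants: 4 (2Z,6Z)-7-iodo-3-methylocta-2,6-dienyl triethylsilyl ether; 5 2,2-dimethoxyacetaldehyde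
Product: 7 (3Z,7Z)-1,1-dimethoxy-3,7-dimethyl-9-(triethylsilyloxy)nona-3,7-dien-2-ol, via vinyllithium 6 (not isolated)
Conditions: t-BuLi (2 equiv), Et2O, −78 °C; then 5 (commercial aqueous solution, dried azeotropically), −78 °C; H2O
Reagents that add atoms: none
Why: Iodine–lithium exchange retains the olefin geometry and the vinyllithium adds 1,2 to the aldehyde to form C9–C10, the new carbinol centre C9 arising without control, which is harmless because step 12 erases it.

Step 5
Reactants: 7 (3Z,7Z)-1,1-dimethoxy-3,7-dimethyl-9-(triethylsilyloxy)nona-3,7-dien-2-ol; 8 methyl 2-(bromomethyl)acrylate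
Product: 9 C9–O–C13 acrylate ether
Conditions: NaH, THF, 0 °C; then 8, cat. Bu4NI
Reagents that add atoms: none
Why: Williamson etherification with a 2-(alkoxycarbonyl)allyl bromide, for which SN2 and SN2′ attack give the same product, the neighbouring acetal (instead of a silyl ether) excluding O-to-O protecting-group migration in the alkoxide.

Step 6
Reactants: 9 C9–O–C13 acrylate ether
Product: 10 Z-enal (C6 aldehyde)
Conditions: (COCl)2, DMSO, CH2Cl2, −78 to −35 °C; Et3N, −78 °C
Reagents that add atoms: none
Why: Swern oxidation used as an oxidative desilylation, in which the chlorosulfonium salt attacks the unhindered primary allylic TES ether directly, the low temperature keeps the neral-type Z-enal from isomerising, and acetal and acrylate are inert.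

Step 7
Reactants: 10 Z-enal (C6 aldehyde)
Product: 11 (9R)-vinyl carbinol (C6–OH)
Conditions: CH2=CHMgBr, ZnCl2, Et2O/dioxane (gives divinylzinc, salts filtered off); (+)-MIB (10 mol %), PhMe/hexane, −20 to 0 °C
Reagents that add atoms: vinylmagnesium bromide, C=C[Mg]Br
Why: Ligand-accelerated catalytic asymmetric addition of a vinylzinc reagent to an aldehyde, in which (−)-MIB directs organozincs to the Si face, so its enantiomer should deliver vinyl to the Re face and set C6 (R in 11, the same spatial arrangement as 6S in the target), with esters and acetal inert to organozincs.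

Step 8
Reactants: 11 (9R)-vinyl carbinol (C6–OH)
Product: 12 seco acid
Conditions: LiOH, THF/H2O, 0 °C to rt; aq. NaHSO4 to pH 4
Reagents that add atoms: lithium hydroxide, [Li+].[OH-]
Why: Saponification of the unhindered methyl ester, with a mildly acidic work-up that spares the bis-allylic alcohol and the acetal.

Step 9
Reactants: 12 seco acid
Product: 13 thirteen-membered macrolactone
Conditions: MNBA, DMAP, CH2Cl2 (1 mM, slow addition), rt
Reagents that add atoms: none
Why: Shiina macrolactonisation under high dilution acylates the C6 alcohol with retention, and its basic, non-ionising conditions avoid allylic transposition of the bis-allylic alcohol.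

Step 10
Reactants: 13 thirteen-membered macrolactone
Product: 14 butenolide-bridged twelve-membered ether acetal
Conditions: Hoveyda–Grubbs II (10 mol %), 1,4-benzoquinone (cat.), PhMe (2 mM), 80 °C
Reagents that add atoms: none
Why: Ring-closing metathesis of an allylic 2-substituted acrylate to a butenolide, a well-used five-ring closure run here transannularly, in which the monosubstituted vinyl group initiates, the trisubstituted Z-olefins are too hindered to compete, loss of ethene drives the reaction and C6 is untouched.

Step 11
Reactants: 14 butenolide-bridged twelve-membered ether acetal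
Product: 16 twelve-membered ether aldehyde, via lutidinium salt 15 (not isolated)
Conditions: TESOTf, 2,6-lutidine, CH2Cl2, 0 °C; then H2O; used at once
Reagents that add atoms: water, O
Why: Acetal cleavage by the silyl triflate/2,6-lutidine pyridinium-salt method followed by water, which works under weakly basic conditions and so avoids acid-induced ionisation of the allylic C–O bonds and conjugation of the β,γ-unsaturated aldehyde.

Step 12
Reactants: 16 twelve-membered ether aldehyde
Product: 19 8-epi-hydroxy germacranolide, via enol silane 17 (not isolated), via silyl ether 18 (not isolated)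
Conditions: TESOTf (1.1 equiv), Et3N, CH2Cl2, −78 °C; hexane, filtration under Ar; PhMe (5 mM), 90 °C; then HF·pyridine, THF, 0 °C
Reagents that add atoms: none
Why: Soft enolisation of the doubly activated C9–H should give the (Z)-1-siloxy-2-allyloxy-diene 17 (siloxy cis to the ring oxygen, favoured by the cis effect of 1,2-dioxy-olefins and by avoidance of A1,3 strain with the C10 methyl), whose allyl vinyl ether unit C8=C9–O–C13–C11=C7 undergoes a concerted suprafacial [3,3]-sigmatropic siloxy-Claisen shift that breaks O–C13 and forms C7–C8. The closest known reactions are the ring-contracting Ireland–Claisen rearrangement of macrolactones and the oxy-Claisen rearrangement of enol derivatives of α-allyloxy carbonyl compounds, and the donor at C8, the ester acceptor on C11 and the enone conjugation gained at C9 all lower the barrier. The ten-membered carbocycle is closed transannularly through the six-centre transition state, C8 entering the ring while O, C13 and C11 leave it (12 to 10), and the γ-lactone ring is carried through unchanged. C7 is controlled by C6, because the C5–C10 tether holds the enol ether on the butenolide face that bears C5, so C8 is delivered cis to C5 and H6/H7 end up cis. C8 is controlled by the Z enol geometry together with a boat-like transition state, usual for allyl units embedded in small rings and the only one the Z,Z tether should span (a chair would demand an anti C6–C7–C8–C9 torsion), which gives 8S, the epimer that step 16 inverts. The step needs enolisation of the aldehyde in preference to the butenolide γ-C–H at C6, secured by the far higher acidity of the O-silylated aldehyde at −78 °C with one equivalent of triflate, and periselectivity over a [1,5]-H shift of the Z-diene, secured by the moderate temperature that the push–pull substitution allows.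

Step 13
Reactants: 20 angelic acid
Product: 21 (Z)-2-methylbut-2-en-1-ol
Conditions: LiAlH4, Et2O, 0 °C
Reagents that add atoms: none
Why: Hydride reduction of the carboxylic acid to the allylic alcohol, which leaves the trisubstituted Z-olefin and its geometry intact at low temperature.

Step 14
Reactants: 21 (Z)-2-methylbut-2-en-1-ol
Product: 22 [(2R,3S)-2,3-dimethyloxiran-2-yl]methanol
Conditions: Ti(OiPr)4, D-(−)-DIPT, t-BuOOH, 4 Å MS, CH2Cl2, −20 °C
Reagents that add atoms: tert-butyl hydroperoxide, CC(C)(C)OO
Why: Sharpless asymmetric epoxidation, in which syn oxygen transfer keeps the Z relationship (C3-methyl cis to CH2OH) and the D-(−)-tartrate selects the olefin face that gives 2R,3S, opposite to the 2S series obtained with L-(+)-tartrate.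

Step 15
Reactants: 22 [(2R,3S)-2,3-dimethyloxiran-2-yl]methanol
Product: 23 (2S,3S)-2,3-dimethyloxirane-2-carboxylic acid
Conditions: TEMPO (cat.), PhI(OAc)2, MeCN/H2O, rt
Reagents that add atoms: water, O
Why: Oxoammonium (TEMPO) oxidation of the primary alcohol through the aldehyde hydrate to the acid under near-neutral conditions that spare the epoxide, the C2 descriptor changing only through CIP priorities.

Step 16
Reactants: 19 8-epi-hydroxy germacranolide; 23 (2S,3S)-2,3-dimethyloxirane-2-carboxylic acid
Product: 24 target CNP0183761.1
Conditions: PPh3, DIAD, PhMe/THF, 0 °C (betaine pre-formed, then 23, then 19), to rt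
Reagents that add atoms: none
Why: Mitsunobu esterification, in which the carboxylate displaces the C8 oxyphosphonium group by SN2 (accelerated by the adjacent C9 carbonyl) with clean inversion 8S to 8R, and pre-forming the betaine keeps free phosphine away from the α-methylene lactone.

**Compound list**
1 | nerol, (2Z)-3,7-dimethylocta-2,6-dien-1-ol | CC(C)=CCC/C(C)=C\CO | starting material
2 | neryl triethylsilyl ether | CC(C)=CCC/C(C)=C\CO[Si](CC)(CC)CC | intermediate
3 | (4Z)-4-methyl-6-(triethylsilyloxy)hex-4-enal | O=CCC/C(C)=C\CO[Si](CC)(CC)CC | intermediate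
4 | (2Z,6Z)-7-iodo-3-methylocta-2,6-dienyl triethylsilyl ether | C/C(I)=C/CC/C(C)=C\CO[Si](CC)(CC)CC | intermediate
5 | 2,2-dimethoxyacetaldehyde | COC(OC)C=O | starting material
6 | (Z)-vinyllithium from 4 (Li in place of I, not isolated) | C/C([Li])=C/CC/C(C)=C\CO[Si](CC)(CC)CC | intermediate
7 | (3Z,7Z)-1,1-dimethoxy-3,7-dimethyl-9-(triethylsilyloxy)nona-3,7-dien-2-ol (C9 epimers) | COC(OC)C(O)/C(C)=C\CC/C(C)=C\CO[Si](CC)(CC)CC | intermediate
8 | methyl 2-(bromomethyl)acrylate | C=C(CBr)C(=O)OC | starting material
9 | methyl 2-({[(3Z,7Z)-1,1-dimethoxy-3,7-dimethyl-9-(triethylsilyloxy)nona-3,7-dien-2-yl]oxy}methyl)acrylate | COC(OC)C(OCC(=C)C(=O)OC)/C(C)=C\CC/C(C)=C\CO[Si](CC)(CC)CC | intermediate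
10 | methyl 2-({[(3Z,7Z)-1,1-dimethoxy-3,7-dimethyl-9-oxonona-3,7-dien-2-yl]oxy}methyl)acrylate | COC(OC)C(OCC(=C)C(=O)OC)/C(C)=C\CC/C(C)=C\C=O | intermediate
11 | methyl 2-({[(3Z,7Z,9R)-9-hydroxy-1,1-dimethoxy-3,7-dimethylundeca-3,7,10-trien-2-yl]oxy}methyl)acrylate | COC(OC)C(OCC(=C)C(=O)OC)/C(C)=C\CC/C(C)=C\[C@H](O)C=C | intermediate
12 | 2-({[(3Z,7Z,9R)-9-hydroxy-1,1-dimethoxy-3,7-dimethylundeca-3,7,10-trien-2-yl]oxy}methyl)acrylic acid | COC(OC)C(OCC(=C)C(=O)O)/C(C)=C\CC/C(C)=C\[C@H](O)C=C | intermediate
13 | (7Z,11Z,13R)-6-(dimethoxymethyl)-7,11-dimethyl-3-methylidene-13-vinyl-1,5-dioxacyclotrideca-7,11-dien-2-one | C=C[C@H]1OC(=O)C(=C)COC(C(OC)OC)/C(C)=C\CC/C(C)=C\1 | intermediate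
14 | (5Z,9Z,11S)-4-(dimethoxymethyl)-5,9-dimethyl-3,12-dioxabicyclo[9.2.1]tetradeca-1(14),5,9-trien-13-one | O=C1O[C@@H]2C=C1COC(C(OC)OC)/C(C)=C\CC/C(C)=C\2 | intermediate
15 | N-(α-methoxyalkyl)-2,6-lutidinium triflate derived from 14 (one OMe replaced by lutidinium, not isolated) | O=C1O[C@@H]2C=C1COC(C(OC)[n+]3c(C)cccc3C)/C(C)=C\CC/C(C)=C\2.[O-]S(=O)(=O)C(F)(F)F | intermediate
16 | (5Z,9Z,11S)-5,9-dimethyl-13-oxo-3,12-dioxabicyclo[9.2.1]tetradeca-1(14),5,9-triene-4-carbaldehyde | O=C1O[C@@H]2C=C1COC(C=O)/C(C)=C\CC/C(C)=C\2 | intermediate
17 | (5Z,9Z,11S)-5,9-dimethyl-4-[(Z)-(triethylsilyloxy)methylidene]-3,12-dioxabicyclo[9.2.1]tetradeca-1(14),5,9-trien-13-one (not isolated) | O=C1O[C@@H]2C=C1CO/C(=C\O[Si](CC)(CC)CC)/C(C)=C\CC/C(C)=C\2 | intermediate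
18 | (1(10)Z,4Z,6S,7S,8S)-9-oxo-8-(triethylsilyloxy)germacra-1(10),4,11(13)-trien-12,6-olide (not isolated) | C=C1C(=O)O[C@H]2/C=C(/C)CC/C=C(/C)C(=O)[C@@H](O[Si](CC)(CC)CC)[C@@H]12 | intermediate
19 | (1(10)Z,4Z)-8-hydroxy-9-oxogermacra-1(10),4,11(13)-trien-12,6-olide, 6S,7R,8S (H6/H7 cis, OH epimeric to the target ester, C7 spatially as in the target and its descriptor changed only by CIP priorities) | C=C1C(=O)O[C@H]2/C=C(/C)CC/C=C(/C)C(=O)[C@@H](O)[C@@H]12 | intermediate
20 | angelic acid, (Z)-2-methylbut-2-enoic acid | C/C=C(/C)C(=O)O | starting material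
21 | (Z)-2-methylbut-2-en-1-ol | C/C=C(/C)CO | intermediate
22 | [(2R,3S)-2,3-dimethyloxiran-2-yl]methanol | OC[C@@]1(C)O[C@H]1C | intermediate
23 | (2S,3S)-2,3-dimethyloxirane-2-carboxylic acid | OC(=O)[C@@]1(C)O[C@H]1C | intermediate
24 | (1(10)Z,4Z,6S,7S,8R)-8-[(2S,3S)-2,3-dimethyloxirane-2-carbonyloxy]-9-oxogermacra-1(10),4,11(13)-trien-12,6-olide, CNP0183761.1 | C=C1C(=O)O[C@H]2/C=C(/C)CC/C=C(/C)C(=O)[C@H](OC(=O)[C@@]3(C)O[C@H]3C)[C@@H]12 | target

Total step count: 16. Longest linear sequence: 13 (steps 1–12 and 16).

**Steps most likely to fail**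

1. **Step 12.**
   - What may go wrong: the transannular boat-like transition state may be strained enough that, at the temperature needed, the Z-dienol silane is consumed by a [1,5]-hydrogen shift. Prolonged exposure to triflate and amine may also enolise the butenolide γ-position and erode the C6 configuration.
   - Fallback: replace the neutral thermal rearrangement by the charge-accelerated anionic oxy-Claisen rearrangement.
   - It sets out from aldehyde 16. KHMDS (1.0 equiv, PhMe/THF, −78 °C) should give the chelated potassium (Z)-enolate F1.
   - F1 should rearrange between −78 and −20 °C to the potassium alkoxide F2. A quench with acetic acid at −78 °C gives 19, where the route is rejoined.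

2. **Step 10.**
   - What may go wrong: the two olefins meet only in the s-cis ester rotamer, which is unfavourable inside a thirteen-membered lactone. Catalyst decay, olefin isomerisation or ring-opening oligomerisation may therefore outrun closure.
   - Fallback: reverse the order of the two ring closures.
   - It sets out from hydroxy ester 11 and bypasses 12 and 13. Macrocyclic ring-closing metathesis, assisted by the free allylic hydroxyl group, should give the twelve-membered (Z)-hydroxy enoate F3.
   - Because metathesis is reversible and only the Z isomer can lactonise (cat. PPTS), the lactonisation drains the equilibrium towards 14, where the route is rejoined.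

3. **Step 16.**
   - What may go wrong: the phosphine may add to the α-methylene lactone. The oxyphosphonium salt may eliminate towards a C7=C8 enone. Inversion at the hindered C8 may be incomplete.
   - Fallback: a two-stage sulfonate displacement.
   - It sets out from 19. MsCl/Et3N (CH2Cl2, −20 °C) gives the α-keto mesylate F4.
   - F4 is displaced by the caesium carboxylate F5 (from 23 and Cs2CO3) in DMF at rt with inversion, arriving at 24.

**Further compounds**
F1 | step 12 | potassium (Z)-enolate of aldehyde 16 | O=C1O[C@@H]2C=C1CO/C(=C\[O-])/C(C)=C\CC/C(C)=C\2.[K+]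
F2 | step 12 | potassium C8-alkoxide of 19 | C=C1C(=O)O[C@H]2/C=C(/C)CC/C=C(/C)C(=O)[C@@H]([O-])[C@@H]12.[K+]
F3 | step 10 | twelve-membered (Z)-γ-hydroxy enoate, methyl ester with C6–OH cis to CO2Me across C7=C11 | COC(=O)/C1=C\[C@@H](O)/C=C(/C)CC/C=C(/C)C(C(OC)OC)OC1
F4 | step 16 | C8 methanesulfonate of 19 | C=C1C(=O)O[C@H]2/C=C(/C)CC/C=C(/C)C(=O)[C@@H](OS(C)(=O)=O)[C@@H]12
F5 | step 16 | caesium (2S,3S)-2,3-dimethyloxirane-2-carboxylate | [Cs+].[O-]C(=O)[C@@]1(C)O[C@H]1C
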